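**Plan**
1. Retrosynthesis first cuts the two ester C–O bonds (C3–O–isovaleryl, side-chain O–senecioyl), then takes the formyl oxygen and the C=CH2 bond back to a C(CH3)2OH group on C2.
2. The C3–O bond is traced to a C3–Si bond and that to a C3–H bond. The last cuts are the C2–H/C3–H bonds of ring B (back to a benzofuran) and the O1–C2 and C3–C3a bonds (back to an iodophenol and an alkyne).
3. Forward: ring B is annulated onto ring A, the ketone and then the furan double bond are reduced, a temporary oxasilolane ring is closed onto C3 and oxidised away, and the C2 group and the two esters are finished.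
4. Enabling feature: in ring B (O1, C2, C3) the C3 oxygen is cis to the three-carbon group on C2. With the central carbon of that group as a tertiary carbinol, its oxygen is 1,3 to C3, so a silicon on it reaches the cis C3–H through a five-membered ring and no other C–H bond in that way.
5. Stereochemistry: side-chain (S) from Noyori transfer hydrogenation; C2 from catalyst-controlled hydrogenation of the benzofuran; C3 relayed from C2 by the silicon tether and kept by Tamao–Fleming oxidation with retention.

Key step: step 6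

Assumption: in step 4 the (R,R) antipode of the carbene ligand is taken to be the one that gives (S) at C2; if a first run shows the opposite sense, the (S,S) ligand is used and nothing else changes.

**Route**

Step 1
Reactants: 1 1-(4-hydroxy-3-iodophenyl)ethanone; 2 2-methylbut-3-yn-2-ol
Product: 4 1-[2-(2-hydroxypropan-2-yl)-1-benzofuran-5-yl]ethanone, via 2-alkynylphenol 3 (not isolated)
Conditions: PdCl2(PPh3)2 (2 mol %), CuI (4 mol %), Et3N, DMF, 60 °C
Reagents that add atoms: none
Why: Sonogashira coupling at the C–I bond followed in the same pot by metal-assisted 5-endo-dig attack of the ortho phenoxide on the alkyne is the standard benzofuran annulation of 2-iodophenols, and the tertiary propargylic alcohol and the ketone are inert to it.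

Step 2
Reactants: 4 1-[2-(2-hydroxypropan-2-yl)-1-benzofuran-5-yl]ethanone
Product: 5 (1S)-1-[2-(2-hydroxypropan-2-yl)-1-benzofuran-5-yl]ethan-1-ol
Conditions: RuCl(p-cymene)[(S,S)-TsDPEN] (1 mol %), HCO2Na, H2O/MeOH (1:1), 40 °C
Reagents that add atoms: none
Why: Noyori asymmetric transfer hydrogenation of an aryl methyl ketone, in which the (S,S)-TsDPEN ruthenium hydride reduces through the six-membered outer-sphere transition state to the (S)-1-arylethanol, while the near-neutral formate medium spares the acid-labile tertiary furyl carbinol and the furan double bond.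

Step 3
Reactants: 5 (1S)-1-[2-(2-hydroxypropan-2-yl)-1-benzofuran-5-yl]ethan-1-ol
Product: 6 2-{5-[(1S)-1-{[tert-butyl(dimethyl)silyl]oxy}ethyl]-1-benzofuran-2-yl}propan-2-ol
Conditions: TBSCl, imidazole, DMF, 0 °C to rt
Reagents that add atoms: tert-butyldimethylsilyl chloride, CC(C)(C)[Si](C)(C)Cl
Why: Silyl ether formation with TBSCl/imidazole is fast at the secondary benzylic hydroxyl and leaves the hindered tertiary one free to carry the tether later.

Step 4
Reactants: 6 2-{5-[(1S)-1-{[tert-butyl(dimethyl)silyl]oxy}ethyl]-1-benzofuran-2-yl}propan-2-ol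
Product: 7 2-[(2S)-5-[(1S)-1-{[tert-butyl(dimethyl)silyl]oxy}ethyl]-2,3-dihydro-1-benzofuran-2-yl]propan-2-ol
Conditions: Ru(cod)(2-methylallyl)2 (5 mol %), 1,3-bis[(1R)-1-(naphthalen-1-yl)ethyl]-4,5-dihydroimidazolium tetrafluoroborate (10 mol %), KOtBu (15 mol %), hexane; then 6, H2 (60 bar), 40 °C
Reagents that add atoms: none
Why: Enantioselective hydrogenation of a 2-substituted benzofuran with a chiral ruthenium N-heterocyclic carbene catalyst adds H2 syn to one face of the C2=C3 bond only, so C2 is set by the catalyst (the remote side-chain centre has no influence) while ring A and the silyl ether are untouched.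

Step 5
Reactants: 7 2-[(2S)-5-[(1S)-1-{[tert-butyl(dimethyl)silyl]oxy}ethyl]-2,3-dihydro-1-benzofuran-2-yl]propan-2-ol; 8 diethylsilane
Product: 9 (2S)-5-[(1S)-1-{[tert-butyl(dimethyl)silyl]oxy}ethyl]-2-{2-[(diethylsilyl)oxy]propan-2-yl}-2,3-dihydro-1-benzofuran (the diethyl(hydrido)silyl ether of 7)
Conditions: [Ir(cod)OMe]2 (0.5 mol %), THF, rt; volatiles removed, used crude
Reagents that add atoms: none
Why: Iridium-catalysed dehydrogenative coupling of an alcohol with a dihydrosilane stops at the alkoxy(hydrido)silane when the silane is in excess and also serves hindered tertiary hydroxyls, so the tether is attached without base or chloride.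

Step 6
Reactants: 9 (2S)-5-[(1S)-1-{[tert-butyl(dimethyl)silyl]oxy}ethyl]-2-{2-[(diethylsilyl)oxy]propan-2-yl}-2,3-dihydro-1-benzofuran
Product: 10 cis-fused oxasilolane: a 2,2-diethyl-1,2-oxasilolane ring (O–SiEt2–C3–C2–CMe2) fused across C2–C3 of 5-[(1S)-1-{[tert-butyl(dimethyl)silyl]oxy}ethyl]-2,3-dihydro-1-benzofuran; C2 (R) and C3 (R) in benzofuran numbering, silicon and the CMe2 carbon on the same face
Conditions: [Ir(cod)OMe]2 (2 mol %), 3,4,7,8-tetramethyl-1,10-phenanthroline (5 mol %), norbornene (1.5 equiv), THF, 100 °C, sealed tube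
Reagents that add atoms: none
Why: The Si–H bond of 9 adds oxidatively to the phenanthroline-ligated iridium, norbornene takes up the hydrogen, and the iridium silyl cleaves the C3–H bond on the tether side within a six-membered iridacycle (Ir–Si–O–C–C2–C3) before C–Si reductive elimination releases 10. The closest known reaction is the hydroxyl-directed iridium-catalysed silylation of secondary C(sp3)–H bonds gamma to the oxygen of (hydrido)silyl ethers, used to make 1,3-diols. The one ring that closes is the five-membered oxasilolane, formed by C3–Si bond formation as a cis-fused bicycle on ring B, since a trans fusion of two five-membered rings is out of reach. The new stereocentre C3 is therefore fixed by C2 alone: silicon enters on the face that carries the carbinol carbon. The step needs site selectivity over all other C–H bonds, and the tether length secures it: the methyl and C2 hydrogens would close four-membered rings, the aromatic C4–H and C7–H seven-membered ones, and the side chain cannot be reached.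

Step 7
Reactants: 10 cis-fused oxasilolane
Product: 11 (2S,3R)-5-[(1S)-1-{[tert-butyl(dimethyl)silyl]oxy}ethyl]-2-(2-hydroxypropan-2-yl)-2,3-dihydro-1-benzofuran-3-ol (2,3-cis)
Conditions: H2O2 (30 % aq.), KHCO3, THF/MeOH, 50 °C
Reagents that add atoms: hydrogen peroxide, OO
Why: Tamao–Fleming oxidation of the alkoxy-activated C–Si bond moves C3 from silicon to peroxide oxygen with retention, so the C3 hydroxyl appears cis to the C2 substituent, and the strained Si–O ring should allow fluoride-free conditions that keep the TBS ether.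

Step 8
Reactants: 11 (2S,3R)-5-[(1S)-1-{[tert-butyl(dimethyl)silyl]oxy}ethyl]-2-(2-hydroxypropan-2-yl)-2,3-dihydro-1-benzofuran-3-ol; 12 3-methylbutanoyl chloride
Product: 13 (2S,3R)-5-[(1S)-1-{[tert-butyl(dimethyl)silyl]oxy}ethyl]-2-(2-hydroxypropan-2-yl)-2,3-dihydro-1-benzofuran-3-yl 3-methylbutanoate
Conditions: pyridine, DMAP (cat.), CH2Cl2, 0 °C
Reagents that add atoms: none
Why: Acylation with an acid chloride under pyridine/DMAP takes the secondary C3 hydroxyl and not the tertiary one for steric reasons, and the basic medium avoids ionisation of the benzylic C3–O bond.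

Step 9
Reactants: 13 (2S,3R)-5-[(1S)-1-{[tert-butyl(dimethyl)silyl]oxy}ethyl]-2-(2-hydroxypropan-2-yl)-2,3-dihydro-1-benzofuran-3-yl 3-methylbutanoate
Product: 14 (2R,3R)-5-[(1S)-1-{[tert-butyl(dimethyl)silyl]oxy}ethyl]-2-(prop-1-en-2-yl)-2,3-dihydro-1-benzofuran-3-yl 3-methylbutanoate
Conditions: Burgess reagent, toluene, 60 °C
Reagents that add atoms: none
Why: Burgess dehydration (syn elimination of the tertiary sulfamate under neutral conditions) should remove one of six methyl hydrogens in preference to the single hindered C2–H, giving the isopropenyl group as is usual for 2-(2-hydroxypropan-2-yl) cyclic ethers, and neither stereocentre is touched.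

Step 10
Reactants: 14 (2R,3R)-5-[(1S)-1-{[tert-butyl(dimethyl)silyl]oxy}ethyl]-2-(prop-1-en-2-yl)-2,3-dihydro-1-benzofuran-3-yl 3-methylbutanoate
Product: 16 (2R,3R)-5-[(1S)-1-{[tert-butyl(dimethyl)silyl]oxy}ethyl]-2-(3-oxoprop-1-en-2-yl)-2,3-dihydro-1-benzofuran-3-yl 3-methylbutanoate, via allylic alcohol 15 (not isolated)
Conditions: SeO2 (2 equiv), 1,4-dioxane, 70 °C
Reagents that add atoms: selenium dioxide, O=[Se]=O
Why: Riley allylic oxidation (ene reaction of SeO2, then 2,3-sigmatropic shift) attacks the methyl of a 1,1-disubstituted alkene in preference to an allylic methine, as in the conversion of terpenoid isopropenyl groups into 2-substituted acroleins, and the alcohol formed first is oxidised on to the aldehyde.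

Step 11
Reactants: 16 (2R,3R)-5-[(1S)-1-{[tert-butyl(dimethyl)silyl]oxy}ethyl]-2-(3-oxoprop-1-en-2-yl)-2,3-dihydro-1-benzofuran-3-yl 3-methylbutanoate
Product: 17 (2R,3R)-5-[(1S)-1-hydroxyethyl]-2-(3-oxoprop-1-en-2-yl)-2,3-dihydro-1-benzofuran-3-yl 3-methylbutanoate
Conditions: HF·pyridine, pyridine, THF, 0 °C to rt
Reagents that add atoms: none
Why: Fluoride cleavage of the Si–O bond with pyridine-buffered HF·pyridine is not basic enough to eliminate the C3 ester (which would aromatise ring B) and not acidic enough to ionise the benzylic alcohol.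

Step 12
Reactants: 17 (2R,3R)-5-[(1S)-1-hydroxyethyl]-2-(3-oxoprop-1-en-2-yl)-2,3-dihydro-1-benzofuran-3-yl 3-methylbutanoate; 18 3-methylbut-2-enoyl chloride
Product: 19 (1S)-1-[(2R,3R)-3-[(3-methylbutanoyl)oxy]-2-(3-oxoprop-1-en-2-yl)-2,3-dihydro-1-benzofuran-5-yl]ethyl 3-methylbut-2-enoate
Conditions: pyridine, DMAP (cat.), CH2Cl2, −20 to 0 °C
Reagents that add atoms: none
Why: Acylation of the secondary benzylic alcohol with the acid chloride at low temperature, a weak base being chosen so that the chloride is not deprotonated to the vinylketene and the enal with its labile C2–H survives; the carbinol carbon is not involved and keeps (S).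

**Compound list**

1 | 1-(4-hydroxy-3-iodophenyl)ethanone | CC(=O)c1ccc(O)c(I)c1 | starting material
2 | 2-methylbut-3-yn-2-ol | CC(C)(O)C#C | starting material
3 | 1-[4-hydroxy-3-(3-hydroxy-3-methylbut-1-yn-1-yl)phenyl]ethanone | CC(=O)c1ccc(O)c(C#CC(C)(C)O)c1 | intermediate
4 | 1-[2-(2-hydroxypropan-2-yl)-1-benzofuran-5-yl]ethanone | CC(=O)c1ccc2oc(C(C)(C)O)cc2c1 | intermediate
5 | (1S)-1-[2-(2-hydroxypropan-2-yl)-1-benzofuran-5-yl]ethan-1-ol | CC(C)(O)c1cc2cc([C@H](C)O)ccc2o1 | intermediate
6 | 2-{5-[(1S)-1-{[tert-butyl(dimethyl)silyl]oxy}ethyl]-1-benzofuran-2-yl}propan-2-ol | CC(C)(O)c1cc2cc([C@H](C)O[Si](C)(C)C(C)(C)C)ccc2o1 | intermediate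
7 | 2-[(2S)-5-[(1S)-1-{[tert-butyl(dimethyl)silyl]oxy}ethyl]-2,3-dihydro-1-benzofuran-2-yl]propan-2-ol | CC(C)(O)[C@H]1Oc2ccc([C@H](C)O[Si](C)(C)C(C)(C)C)cc2C1 | intermediate
8 | diethylsilane | CC[SiH2]CC | starting material
9 | (2S)-5-[(1S)-1-{[tert-butyl(dimethyl)silyl]oxy}ethyl]-2-{2-[(diethylsilyl)oxy]propan-2-yl}-2,3-dihydro-1-benzofuran | CC(C)(O[SiH](CC)CC)[C@H]1Oc2ccc([C@H](C)O[Si](C)(C)C(C)(C)C)cc2C1 | intermediate
10 | cis-fused oxasilolane (O–SiEt2–C3–C2–CMe2 ring on ring B; C2 R, C3 R; side chain (S) TBS ether) | CC3(C)[C@H]1Oc2ccc([C@H](C)O[Si](C)(C)C(C)(C)C)cc2[C@H]1[Si](CC)(CC)O3 | intermediate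
11 | (2S,3R)-5-[(1S)-1-{[tert-butyl(dimethyl)silyl]oxy}ethyl]-2-(2-hydroxypropan-2-yl)-2,3-dihydro-1-benzofuran-3-ol | CC(C)(O)[C@H]1Oc2ccc([C@H](C)O[Si](C)(C)C(C)(C)C)cc2[C@H]1O | intermediate
12 | 3-methylbutanoyl chloride | CC(C)CC(=O)Cl | starting material
13 | (2S,3R)-5-[(1S)-1-{[tert-butyl(dimethyl)silyl]oxy}ethyl]-2-(2-hydroxypropan-2-yl)-2,3-dihydro-1-benzofuran-3-yl 3-methylbutanoate | CC(C)(O)[C@H]1Oc2ccc([C@H](C)O[Si](C)(C)C(C)(C)C)cc2[C@H]1OC(=O)CC(C)C | intermediate
14 | (2R,3R)-5-[(1S)-1-{[tert-butyl(dimethyl)silyl]oxy}ethyl]-2-(prop-1-en-2-yl)-2,3-dihydro-1-benzofuran-3-yl 3-methylbutanoate | C=C(C)[C@H]1Oc2ccc([C@H](C)O[Si](C)(C)C(C)(C)C)cc2[C@H]1OC(=O)CC(C)C | intermediate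
15 | (2R,3R)-5-[(1S)-1-{[tert-butyl(dimethyl)silyl]oxy}ethyl]-2-(3-hydroxyprop-1-en-2-yl)-2,3-dihydro-1-benzofuran-3-yl 3-methylbutanoate | C=C(CO)[C@H]1Oc2ccc([C@H](C)O[Si](C)(C)C(C)(C)C)cc2[C@H]1OC(=O)CC(C)C | intermediate
16 | (2R,3R)-5-[(1S)-1-{[tert-butyl(dimethyl)silyl]oxy}ethyl]-2-(3-oxoprop-1-en-2-yl)-2,3-dihydro-1-benzofuran-3-yl 3-methylbutanoate | C=C(C=O)[C@H]1Oc2ccc([C@H](C)O[Si](C)(C)C(C)(C)C)cc2[C@H]1OC(=O)CC(C)C | intermediate
17 | (2R,3R)-5-[(1S)-1-hydroxyethyl]-2-(3-oxoprop-1-en-2-yl)-2,3-dihydro-1-benzofuran-3-yl 3-methylbutanoate | C=C(C=O)[C@H]1Oc2ccc([C@H](C)O)cc2[C@H]1OC(=O)CC(C)C | intermediate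
18 | 3-methylbut-2-enoyl chloride | CC(C)=CC(=O)Cl | starting material
19 | (1S)-1-[(2R,3R)-3-[(3-methylbutanoyl)oxy]-2-(3-oxoprop-1-en-2-yl)-2,3-dihydro-1-benzofuran-5-yl]ethyl 3-methylbut-2-enoate | C=C(C=O)[C@H]1Oc2ccc([C@H](C)OC(=O)C=C(C)C)cc2[C@H]1OC(=O)CC(C)C | target

**Count**

Total steps: 12. Longest linear sequence: 12 steps (1 to 19).

**Steps most likely to fail**

1. Step 6. The C–H cleavage at the benzylic ring methylene may be too slow because the iridacycle must form on an already strained five-membered ring, so that redistribution or loss of the hydridosilyl ether wins. The fallback keeps the same hydroxyl as the directing group but uses a radical relay. It sets out from 7, which is carbamoylated with 2,2,2-trifluoroethyl isocyanate (CuCl cat., DMF) to the trifluoroethyl carbamate F1 and N-brominated with acetyl hypobromite to the N-bromocarbamate F2. Irradiation with CBr4 in PhCF3 lets the nitrogen radical abstract a C3 hydrogen by 1,6-transfer through a seven-membered transition state and gives the C3 bromide F3. Ag2CO3 ionises the benzylic bromide and the carbamate carbonyl oxygen closes the cis-fused six-membered iminocarbonate F4, the short tether again dictating the face. Hydrolysis (AcOH/H2O) to the cyclic carbonate F5 and methanolysis (K2CO3, MeOH) return to the route at diol 11.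

2. Step 4. The hindered trisubstituted enol ether next to the tertiary carbinol may be reduced slowly or with poor facial selectivity. The fallback sets C2 by asymmetric epoxidation instead and sets out from 1. Stille coupling with tributyl(3-methylbut-2-en-1-yl)stannane (Pd(PPh3)4, DMF, 80 °C) gives the prenylphenol F6, and TBSCl/imidazole gives the aryl silyl ether F7. Transfer hydrogenation with RuCl(p-cymene)[(S,S)-TsDPEN] and HCO2H/Et3N gives the (S)-alcohol F8, and a second silylation gives the bis-silyl ether F9. Shi epoxidation with the D-fructose-derived ketone (KHSO5, K2CO3, Bu4NHSO4, MeCN/dimethoxymethane/H2O, 0 °C) should give the (R)-epoxide F10 by the spiro transition-state model. K2CO3 in MeOH then frees the phenol selectively, and the phenoxide opens the epoxide 5-exo with inversion at the secondary carbon, which gives (S) at C2 and returns to the route at 7.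

3. Step 10. Selenous acid at 70 °C may ionise the C3 ester (aromatising ring B), or the oxidation may stop at the alcohol or attack the C2–H. The fallback avoids selenium and heat and sets out from 14. Ene-type chlorination with Ca(OCl)2 and CO2 in CH2Cl2/H2O at 0 °C shifts the double bond into the former methyl and gives the allylic chloride F11. Oxidation of the chloride with 4-methylmorpholine N-oxide (NaI cat., MeCN, rt; a Kornblum-type N-oxide oxidation) then gives the enal and returns to the route at 16.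

**Further compounds**

F1 | step 6 | 2-[(2S)-5-[(1S)-1-{[tert-butyl(dimethyl)silyl]oxy}ethyl]-2,3-dihydro-1-benzofuran-2-yl]propan-2-yl N-(2,2,2-trifluoroethyl)carbamate | CC(C)(OC(=O)NCC(F)(F)F)[C@H]1Oc2ccc([C@H](C)O[Si](C)(C)C(C)(C)C)cc2C1
F2 | step 6 | N-bromo derivative of F1 (N-bromo-N-(2,2,2-trifluoroethyl)carbamate) | CC(C)(OC(=O)N(Br)CC(F)(F)F)[C@H]1Oc2ccc([C@H](C)O[Si](C)(C)C(C)(C)C)cc2C1
F3 | step 6 | C3-bromo derivative of F1 (both C3 epimers, C2 geometry unchanged) | CC(C)(OC(=O)NCC(F)(F)F)[C@H]1Oc2ccc([C@H](C)O[Si](C)(C)C(C)(C)C)cc2C1Br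
F4 | step 6 | cis-fused cyclic iminocarbonate (six-membered ring O–C(=NCH2CF3)–O joining the carbinol carbon and C3) | CC3(C)[C@H]1Oc2ccc([C@H](C)O[Si](C)(C)C(C)(C)C)cc2[C@H]1OC(=NCC(F)(F)F)O3
F5 | step 6 | cis-fused cyclic carbonate of diol 11 | CC3(C)[C@H]1Oc2ccc([C@H](C)O[Si](C)(C)C(C)(C)C)cc2[C@H]1OC(=O)O3
F6 | step 4 | 1-[4-hydroxy-3-(3-methylbut-2-en-1-yl)phenyl]ethanone | CC(=O)c1ccc(O)c(CC=C(C)C)c1
F7 | step 4 | 1-[4-{[tert-butyl(dimethyl)silyl]oxy}-3-(3-methylbut-2-en-1-yl)phenyl]ethanone | CC(=O)c1ccc(O[Si](C)(C)C(C)(C)C)c(CC=C(C)C)c1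
F8 | step 4 | (1S)-1-[4-{[tert-butyl(dimethyl)silyl]oxy}-3-(3-methylbut-2-en-1-yl)phenyl]ethan-1-ol | C[C@H](O)c1ccc(O[Si](C)(C)C(C)(C)C)c(CC=C(C)C)c1
F9 | step 4 | bis-TBS ether of F8 (aryl and (S)-benzylic oxygens silylated) | C[C@H](O[Si](C)(C)C(C)(C)C)c1ccc(O[Si](C)(C)C(C)(C)C)c(CC=C(C)C)c1
F10 | step 4 | (R)-epoxide of F9 (3,3-dimethyloxiran-2-ylmethyl group on the ring) | C[C@H](O[Si](C)(C)C(C)(C)C)c1ccc(O[Si](C)(C)C(C)(C)C)c(C[C@H]2OC2(C)C)c1
F11 | step 10 | (2R,3R)-5-[(1S)-1-{[tert-butyl(dimethyl)silyl]oxy}ethyl]-2-(3-chloroprop-1-en-2-yl)-2,3-dihydro-1-benzofuran-3-yl 3-methylbutanoate | C=C(CCl)[C@H]1Oc2ccc([C@H](C)O[Si](C)(C)C(C)(C)C)cc2[C@H]1OC(=O)CC(C)C
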